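ent-Kaurane numbering is used. Rings C and D share C8, C14 and C13; cutting C11–C12 and C13–C14 and joining C11 to C14 turns the bicyclo[3.2.1]octane into a cyclobutanone that is locally symmetric about C8. The key step reverses this: rhodium opens one of the two equivalent CH2–C(=O) bonds and stitches in a tethered vinyl group, closing rings C and D and setting C8 and C13 in one operation. The precursor is a 3,3-disubstituted cyclobutanone whose C8 carries a CH2–C(ketal)–CH=CH2 arm (masked C16 ketone) and a CH2O–acyl arm; the acyl group, the enantiopure cyclohexenecarboxylate of ring A, is a spectator that later closes C9–C10 by tethered Michael addition.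

Key step: step 12

Assumption: the sense of induction of the valine auxiliary (step 5) and of the (R)-bisphosphine (step 12) is taken as written; if either proves opposite, the D-valine ester or the (S)-ligand is used and nothing else changes.

Step 1
Reactants: 1 3-chloro-2-(chloromethyl)prop-1-ene; 2 acrolein
Product: 5 5-(chloromethyl)hexa-1,5-dien-3-ol (racemic), via 3-chloro-2-(iodomethyl)prop-1-ene 3 (not isolated), via the allylzinc iodide 4 (not isolated)
Conditions: 1 (2.5 equiv), NaI (1.2 equiv), acetone, rt; then 2 (1 equiv), Zn dust, THF/sat. aq. NH4Cl, 0 °C → rt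
Reagents that add atoms: none
Why: Aqueous Barbier allylation, in which zinc inserts into the C–I bond of 3 much faster than into C–Cl and the allylzinc 4 adds 1,2 to the enal, so one chloromethyl arm survives; the new carbinol centre is racemic and is erased in step 2.

Step 2
Reactants: 5 5-(chloromethyl)hexa-1,5-dien-3-ol
Product: 6 5-(chloromethyl)hexa-1,5-dien-3-one
Conditions: Dess–Martin periodinane, CH2Cl2, 0 °C → rt; used crude
Reagents that add atoms: none
Why: Dess–Martin oxidation of a secondary allylic alcohol under neutral conditions, chosen so that the skipped alkene is not drawn into conjugation and the allylic chloride is not displaced.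

Step 3
Reactants: 6 5-(chloromethyl)hexa-1,5-dien-3-one
Product: 7 2-[2-(chloromethyl)prop-2-en-1-yl]-2-ethenyl-1,3-dioxolane
Conditions: Me3SiOCH2CH2OSiMe3, Me3SiOSO2CF3 (2 mol%), CH2Cl2, −78 °C; pyridine quench
Reagents that add atoms: 1,2-bis(trimethylsilyloxy)ethane, C[Si](C)(C)OCCO[Si](C)(C)C
Why: Silyl triflate-catalysed ketalisation with the bis-silyl glycol at low temperature leaves enone double bonds in place, whereas protic glycol/acid would add to the vinyl ketone; the chloromethyl-substituted alkene is too electron-poor to attack the transient oxocarbenium ion.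

Step 4
Reactants: 8 tert-butyl 2-oxocyclohexane-1-carboxylate; 9 L-valine tert-butyl ester
Product: 10 tert-butyl 2-{[(2S)-1-tert-butoxy-3-methyl-1-oxobutan-2-yl]amino}cyclohex-1-ene-1-carboxylate
Conditions: AcOH (cat.), 4 Å molecular sieves, toluene, 60 °C
Reagents that add atoms: none
Why: Enamine condensation of a primary amine with a β-keto ester gives the hydrogen-bonded enamino ester, and the mild acid leaves both tert-butyl esters intact.

Step 5
Reactants: 10 the enamino ester
Product: 12 tert-butyl (1R)-1-methyl-2-oxocyclohexane-1-carboxylate, via the C-methylated imine 11 (not isolated)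
Conditions: LiN(iPr)2, toluene, −78 °C; HMPA, then MeI, −78 → −40 °C; 1 M aq. citric acid, rt
Reagents that add atoms: iodomethane, CI; water, O
Why: Auxiliary-controlled alkylation of a chelated lithio-enamine, in which lithium bridges nitrogen and the valine ester carbonyl, the isopropyl group shields one face and iodomethane enters from the other to set C4 as R; mild aqueous acid then hydrolyses imine 11 and returns the auxiliary.

Step 6
Reactants: 12 tert-butyl (1R)-1-methyl-2-oxocyclohexane-1-carboxylate
Product: 13 tert-butyl (1R)-1,3-dimethyl-2-oxocyclohexane-1-carboxylate (both C3 epimers)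
Conditions: LiN(iPr)2, THF, −78 °C; MeI, −78 → 0 °C
Reagents that add atoms: iodomethane, CI
Why: Kinetic enolate alkylation at the only enolisable α-carbon (C10); the new centre is an epimer mixture that becomes sp2 in step 7.

Step 7
Reactants: 13 tert-butyl (1R)-1,3-dimethyl-2-oxocyclohexane-1-carboxylate
Product: 14 tert-butyl (1R)-1,3-dimethyl-2-[(trifluoromethanesulfonyl)oxy]cyclohex-2-ene-1-carboxylate
Conditions: KN(SiMe3)2, THF, −78 °C; N-(5-chloropyridin-2-yl)triflimide, −78 → 0 °C
Reagents that add atoms: N-(5-chloropyridin-2-yl)-1,1,1-trifluoro-N-[(trifluoromethyl)sulfonyl]methanesulfonamide, FC(F)(F)S(=O)(=O)N(c1ccc(Cl)cn1)S(=O)(=O)C(F)(F)F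
Why: Enol triflate formation by O-sulfonylation of the potassium enolate, which can only form toward C10, gives the tetrasubstituted C5=C10 alkene.

Step 8
Reactants: 14 the enol triflate
Product: 15 (6R)-6-(tert-butoxycarbonyl)-2,6-dimethylcyclohex-1-ene-1-carboxylic acid (ring A: C6 acid on C5, C5=C10, C4 R)
Conditions: Pd(OAc)2 (5 mol%), 1,3-bis(diphenylphosphino)propane, CO (1 atm), Et3N, DMF/H2O, 70 °C; then 1 M HCl
Reagents that add atoms: carbon monoxide, [C-]#[O+]; water, O
Why: Palladium-catalysed hydroxycarbonylation, in which zerovalent palladium adds to the C–OTf bond, CO inserts and water cleaves the acyl–palladium, delivers the hindered acid without any ester hydrolysis next to the tert-butyl ester.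

Step 9
Reactants: 15 the ring-A acid; 7 the chloro ketal
Product: 16 1-tert-butyl 2-{2-[(2-ethenyl-1,3-dioxolan-2-yl)methyl]prop-2-en-1-yl} (1R)-1,3-dimethylcyclohex-2-ene-1,2-dicarboxylate
Conditions: Cs2CO3, DMF, 50 °C
Reagents that add atoms: none
Why: SN2 O-alkylation of the cesium carboxylate by a primary allylic chloride forms the hindered C6–O–C7 ester without activating the carboxyl group, so no anhydride can form with the neighbouring tert-butyl ester and the vinyl ketal is untouched.

Step 10
Reactants: 16 the allylic ester; 17 trichloroacetyl chloride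
Product: 19 1-tert-butyl 2-({2,2-dichloro-1-[(2-ethenyl-1,3-dioxolan-2-yl)methyl]-3-oxocyclobutyl}methyl) (1R)-1,3-dimethylcyclohex-2-ene-1,2-dicarboxylate (two diastereomers at the cyclobutane carbon), via dichloroketene 18 (not isolated)
Conditions: Zn–Cu couple, 17 (slow addition), 1,2-dimethoxyethane, Et2O, rt
Reagents that add atoms: none
Why: [2+2] ketene–alkene cycloaddition in which electrophilic dichloroketene picks the 1,1-disubstituted alkene over the hindered, inductively deactivated vinyl ketal and the tetrasubstituted enoate, its carbonyl carbon bonding to the CH2 terminus; dimethoxyethane ties up ZnCl2 to protect the ketal, and the stereogenic cyclobutane carbon loses its chirality in step 11.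

Step 11
Reactants: 19 the dichlorocyclobutanone
Product: 20 1-tert-butyl 2-({1-[(2-ethenyl-1,3-dioxolan-2-yl)methyl]-3-oxocyclobutyl}methyl) (1R)-1,3-dimethylcyclohex-2-ene-1,2-dicarboxylate
Conditions: Zn dust, NH4Cl, MeOH, rt
Reagents that add atoms: none
Why: Reductive dechlorination of an α,α-dichlorocyclobutanone by zinc under near-neutral conditions spares the ketal, both esters and the alkenes, and makes the two CH2–C(=O) arms on C8 equivalent.

Step 12
Reactants: 20 the cyclobutanone
Product: 21 1-tert-butyl 2-{[(1S,5S)-3-oxospiro[bicyclo[3.2.1]octane-6,2′-[1,3]dioxolan]-1-yl]methyl} (1R)-1,3-dimethylcyclohex-2-ene-1,2-dicarboxylate (bicyclic C1 = C8, C5 = C13; same spatial arrangement at C8 and C13 as in 26)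
Conditions: [Rh(C2H4)2Cl]2 (5 mol%), (R)-DTBM-SEGPHOS (12 mol%), 1,4-dioxane, 120 °C
Reagents that add atoms: none
Why: Monovalent rhodium adds oxidatively to the C11–C14 acyl–alkyl bond to give a five-membered acyl–alkyl complex of trivalent rhodium, the vinyl group inserts into Rh–C14 so that C13 bonds to C14, and reductive elimination joins C12 to C11. The closest known reaction type is the rhodium-catalysed intramolecular carboacylation of alkenes by cyclobutanones (cut-and-sew) that gives bridged bicyclic ketones. Ring D closes in the insertion step as a 5-exo addition of the Rh–C14 bond across C13=C12, and ring C closes in the C11–C12 reductive elimination. C8 is set by the chiral bisphosphine, which decides which of the two CH2–C(=O) bonds (equivalent apart from the remote C4 centre) is cleaved, and C13 follows because the one-carbon bridge C14 can span C8 and C13 on one side only. The step needs C–C insertion to beat decarbonylation and β-hydride loss and needs the vinyl group, not the enoate, to react; four-ring strain release, the quaternary C8 and the C16 ketal (gem-disubstituent effect) holding the vinyl group at rhodium, and the hindered tetrasubstituted ring-A alkene should secure this. Any C8/C13 mismatch would be a diastereomer because of C4 and could be removed by chromatography.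

Step 13
Reactants: 21 the bicyclic keto ester
Product: 22 tert-butyl 16,16-(ethylenedioxy)-11-oxo-6,7-seco-17-norkauran-19-oate 6,7-lactone (seven-membered C6(=O)–O–C7 lactone; C9–C10 bond syn to C14 and anti to C15, C20 anti to H9, H5 trans to C20, C19 cis to C20; all six stereocentres as in 26)
Conditions: KOC(CH3)3 (0.3 equiv), t-BuOH/THF, 0 °C → rt
Reagents that add atoms: none
Why: Intramolecular Michael addition under reversible enolisation, in which only the C9 enolate can reach C10 through the ester tether, attack should come from the exo face of ring C (the C14 side, away from the C15–C16 bridge) through a chair-like seven-membered array that sets C10 with C20 anti to H9, and C5 is set by protonation of the lactone enolate to the trans ring fusion, which the alkoxide can also reach by equilibration.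

Step 14
Reactants: 22 the ketal lactone
Product: 23 11,16-dioxo-6,7-seco-17-norkauran-19-oic acid 6,7-lactone
Conditions: CF3CO2H/H2O (9:1), CH2Cl2, 0 °C → rt
Reagents that add atoms: water, O
Why: Acid hydrolysis of the dioxolane and acidolysis of the tert-butyl ester (alkyl–oxygen fission) occur in one operation, before any acid-sensitive exocyclic alkene exists, and touch neither the lactone nor a stereocentre.

Step 15
Reactants: 23 the diketo acid lactone
Product: 24 11-oxo-6,7-secokaur-16-en-19-oic acid 6,7-lactone
Conditions: Ph3PCH3Br (4 equiv), KOC(CH3)3 (4 equiv), THF, 0 °C → rt; pH 4 work-up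
Reagents that add atoms: methyltriphenylphosphonium bromide, C[P+](c1ccccc1)(c1ccccc1)c1ccccc1.[Br-]
Why: Wittig methylenation with excess ylide (one equivalent is taken by the carboxylic acid) should convert only the unhindered five-ring ketone at C16, since the C11 ketone sits next to C9 with its two quaternary neighbours and the lactone carbonyl is hindered.

Step 16
Reactants: 24 the methylene lactone acid
Product: 25 7-hydroxy-11-oxo-6,7-secokaur-16-ene-6,19-dioic acid
Conditions: LiOH, THF/H2O, 0 °C → rt; then 1 M HCl to pH 3, 0 °C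
Reagents that add atoms: lithium hydroxide, [Li+].[OH-]
Why: Saponification of the seven-membered lactone by acyl–oxygen cleavage frees the C6 acid and the C7 alcohol; C5 cannot epimerise once it is α to a carboxylate, and C9–H, wedged between quaternary C8 and C10, should enolise far more slowly than C12–H2.

Step 17
Reactants: 25 the hydroxy diacid
Product: 26 (4R,5S,8R,9S,10S,13S)-7,11-dioxo-6,7-secokaur-16-ene-6,19-dioic acid (ent-kaurane series; CNP0408869.1)
Conditions: Dess–Martin periodinane, CH2Cl2/THF, 0 °C → rt
Reagents that add atoms: none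
Why: Dess–Martin oxidation stops at the aldehyde and tolerates the free acids, the ketone and the alkene, and C7 has no α-hydrogen (C8 is quaternary), so nothing can epimerise.

Compound list
1 | 3-chloro-2-(chloromethyl)prop-1-ene | C=C(CCl)CCl | starting material
2 | acrolein | C=CC=O | starting material
3 | 3-chloro-2-(iodomethyl)prop-1-ene | C=C(CCl)CI | intermediate
4 | [2-(chloromethyl)prop-2-en-1-yl]zinc iodide | C=C(CCl)C[Zn]I | intermediate
5 | 5-(chloromethyl)hexa-1,5-dien-3-ol (racemic) | C=CC(O)CC(=C)CCl | intermediate
6 | 5-(chloromethyl)hexa-1,5-dien-3-one | C=CC(=O)CC(=C)CCl | intermediate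
7 | 2-[2-(chloromethyl)prop-2-en-1-yl]-2-ethenyl-1,3-dioxolane | C=CC1(OCCO1)CC(=C)CCl | intermediate
8 | tert-butyl 2-oxocyclohexane-1-carboxylate | O=C1CCCCC1C(=O)OC(C)(C)C | starting material
9 | L-valine tert-butyl ester | CC(C)[C@H](N)C(=O)OC(C)(C)C | starting material
10 | tert-butyl 2-{[(2S)-1-tert-butoxy-3-methyl-1-oxobutan-2-yl]amino}cyclohex-1-ene-1-carboxylate | CC(C)[C@H](NC1=C(CCCC1)C(=O)OC(C)(C)C)C(=O)OC(C)(C)C | intermediate
11 | tert-butyl (1R)-2-{[(2S)-1-tert-butoxy-3-methyl-1-oxobutan-2-yl]imino}-1-methylcyclohexane-1-carboxylate | CC(C)[C@H](N=C1CCCC[C@@]1(C)C(=O)OC(C)(C)C)C(=O)OC(C)(C)C | intermediate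
12 | tert-butyl (1R)-1-methyl-2-oxocyclohexane-1-carboxylate | CC(C)(C)OC(=O)[C@]1(C)CCCCC1=O | intermediate
13 | tert-butyl (1R)-1,3-dimethyl-2-oxocyclohexane-1-carboxylate (C3 epimers) | CC1CCC[C@@](C)(C(=O)OC(C)(C)C)C1=O | intermediate
14 | tert-butyl (1R)-1,3-dimethyl-2-[(trifluoromethanesulfonyl)oxy]cyclohex-2-ene-1-carboxylate | FC(F)(F)S(=O)(=O)OC1=C(C)CCC[C@@]1(C)C(=O)OC(C)(C)C | intermediate
15 | (6R)-6-(tert-butoxycarbonyl)-2,6-dimethylcyclohex-1-ene-1-carboxylic acid | OC(=O)C1=C(C)CCC[C@@]1(C)C(=O)OC(C)(C)C | intermediate
16 | 1-tert-butyl 2-{2-[(2-ethenyl-1,3-dioxolan-2-yl)methyl]prop-2-en-1-yl} (1R)-1,3-dimethylcyclohex-2-ene-1,2-dicarboxylate | C=CC1(OCCO1)CC(=C)COC(=O)C2=C(C)CCC[C@@]2(C)C(=O)OC(C)(C)C | intermediate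
17 | trichloroacetyl chloride | ClC(Cl)(Cl)C(Cl)=O | starting material
18 | dichloroketene | ClC(Cl)=C=O | intermediate
19 | 2,2-dichlorocyclobutanone ester (two diastereomers at the cyclobutane carbon) | C=CC1(OCCO1)CC2(COC(=O)C3=C(C)CCC[C@@]3(C)C(=O)OC(C)(C)C)CC(=O)C2(Cl)Cl | intermediate
20 | cyclobutanone ester, key-step precursor | C=CC1(OCCO1)CC2(COC(=O)C3=C(C)CCC[C@@]3(C)C(=O)OC(C)(C)C)CC(=O)C2 | intermediate
21 | bicyclo[3.2.1]octan-3-one ester with C16 ketal, key-step product | O1CCOC12C[C@]3(COC(=O)C4=C(C)CCC[C@@]4(C)C(=O)OC(C)(C)C)C[C@H]2CC(=O)C3 | intermediate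
22 | tert-butyl 16,16-(ethylenedioxy)-11-oxo-6,7-seco-17-norkauran-19-oate 6,7-lactone | O1CCOC12C[C@]3(CO5)C[C@H]2CC(=O)[C@H]3[C@]4(C)CCC[C@@](C)(C(=O)OC(C)(C)C)[C@H]4C5=O | intermediate
23 | 11,16-dioxo-6,7-seco-17-norkauran-19-oic acid 6,7-lactone | O=C1C[C@]2(CO5)C[C@H]1CC(=O)[C@H]2[C@]4(C)CCC[C@@](C)(C(=O)O)[C@H]4C5=O | intermediate
24 | 11-oxo-6,7-secokaur-16-en-19-oic acid 6,7-lactone | C=C1C[C@]2(CO5)C[C@H]1CC(=O)[C@H]2[C@]4(C)CCC[C@@](C)(C(=O)O)[C@H]4C5=O | intermediate
25 | 7-hydroxy-11-oxo-6,7-secokaur-16-ene-6,19-dioic acid | C=C1C[C@]2(CO)C[C@H]1CC(=O)[C@H]2[C@]1(C)CCC[C@@](C)(C(=O)O)[C@H]1C(=O)O | intermediate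
26 | (4R,5S,8R,9S,10S,13S)-7,11-dioxo-6,7-secokaur-16-ene-6,19-dioic acid | C=C1C[C@]2(C=O)C[C@H]1CC(=O)[C@H]2[C@]1(C)CCC[C@@](C)(C(=O)O)[C@H]1C(=O)O | target

Total steps: 17. Longest linear sequence: 14 steps (steps 4–8, then 9–17, from compound 8).

Steps most likely to fail

Step 13. The conjugate addition may not take place at the hindered, partly deconjugated enoate, may revert, or may lose to acyl transfer from O7 to C9. Attack on the wrong face at C9 or C10, or protonation at C5 to the cis fusion, would give diastereomeric lactones. Fallback, from 21 back to 22: soft enolisation (Me3SiOSO2CF3, Et3N, CH2Cl2, 0 °C) should give the C9 trimethylsilyl enol ether F1 together with its C11=C12 regioisomer F2. With catalytic HN(SO2CF3)2 at −78 °C, F1 should undergo an intramolecular Mukaiyama–Michael addition to the silyl ketene acetal F3, which aqueous work-up hydrolyses to 22. F2 cannot reach C10 and returns 21 on work-up. This replaces the reversible anionic addition by an irreversible, Lewis-acid-driven one under kinetic control.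

Step 12. After oxidative addition the rhodium acyl may lose CO instead of taking up the alkene, the inserted alkyl may undergo β-hydride elimination, or the ligand may discriminate poorly between the two acyl–carbon bonds. Fallback, from 20 back to 21: condensation with 2-amino-3-methylpyridine gives the N-(3-methylpyridin-2-yl) ketimine F4. The pyridine nitrogen then directs monovalent rhodium ([Rh(C2H4)2Cl]2 with the same bisphosphine or a triarylphosphine) into the imine α C–C bond, a mode known to suppress decarbonylation. Alkene insertion as before gives the bicyclic ketimine F5, and mild aqueous acid releases 21. If ligand control is weak in this mode, the C8/C13 isomers are diastereomers and are separated by chromatography.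

Step 3. The glycol ether may add in conjugate fashion to the vinyl ketone, the skipped alkene may migrate into conjugation, or the vinyl ketal once formed may ionise and cyclise onto the other alkene. Fallback, from 6 back to 7: thiophenol (1 equiv, cat. Et3N, CH2Cl2, −20 °C) adds to the vinyl ketone to give the β-(phenylsulfanyl) ketone F6. Ketalisation as in step 3, now without an enone, gives its dioxolane F7. NaIO4 (MeOH/H2O) gives the sulfoxide F8, and thermal syn-elimination (toluene, 110 °C, CaCO3, P(OMe)3) returns 7.

Further compounds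
F1 | step 13 | trimethylsilyl enol ether of 21 toward C9 (C9=C11) | O1CCOC12C[C@]3(COC(=O)C4=C(C)CCC[C@@]4(C)C(=O)OC(C)(C)C)C[C@H]2CC(O[Si](C)(C)C)=C3
F2 | step 13 | trimethylsilyl enol ether of 21 toward C12 (C11=C12) | O1CCOC12C[C@]3(COC(=O)C4=C(C)CCC[C@@]4(C)C(=O)OC(C)(C)C)C[C@H]2C=C(O[Si](C)(C)C)C3
F3 | step 13 | trimethylsilyl ketene acetal of lactone 22 (C5=C6) | O1CCOC12C[C@]3(CO5)C[C@H]2CC(=O)[C@H]3[C@]4(C)CCC[C@@](C)(C(=O)OC(C)(C)C)C4=C5O[Si](C)(C)C
F4 | step 12 | N-(3-methylpyridin-2-yl) ketimine of 20 | C=CC1(OCCO1)CC2(COC(=O)C3=C(C)CCC[C@@]3(C)C(=O)OC(C)(C)C)CC(=Nc4ncccc4C)C2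
F5 | step 12 | N-(3-methylpyridin-2-yl) ketimine of 21 | O1CCOC12C[C@]3(COC(=O)C4=C(C)CCC[C@@]4(C)C(=O)OC(C)(C)C)C[C@H]2CC(=Nc5ncccc5C)C3
F6 | step 3 | 5-(chloromethyl)-1-(phenylsulfanyl)hex-5-en-3-one | ClCC(=C)CC(=O)CCSc1ccccc1
F7 | step 3 | 2-[2-(chloromethyl)prop-2-en-1-yl]-2-[2-(phenylsulfanyl)ethyl]-1,3-dioxolane | ClCC(=C)CC1(CCSc2ccccc2)OCCO1
F8 | step 3 | 2-[2-(chloromethyl)prop-2-en-1-yl]-2-[2-(phenylsulfinyl)ethyl]-1,3-dioxolane | ClCC(=C)CC1(CCS(=O)c2ccccc2)OCCO1
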